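(The readings were computed from invented constants.)

The reading at 3.0 d first asks how many substrate half-lives fit into it. I built each flask up from that count.

| flask | substrate | partner | remark | time |
|---|---|---|---|---|
| south-east | 31 mM | 29.4 mM | run made earlier |  |
| east | 31 mM | 15 mM | run made earlier |  |
| north-west | 31 mM | 59 mM | run made earlier |  |
| winter | 31 mM (fed, over 2.40 d) | 29.4 mM | a stirred flask in which substrate is dosed at a steady rate over 2.40 d without added volume, worked up at 3.0 d | 3.0 d |
| midnight | 31 mM | 29.4 mM | a single well-mixed tank run continuously and read at steady state, 3.0 d in it on average |  |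
| dawn | 31 mM | 29.4 mM | everything together in a closed stirred flask, run for 3.0 d | 3.0 d |
| dusk | 31 mM | 29.4 mM | one stirred flow tank at steady state, fed with the mixture as stated, mean residence time 15.0 d |  |

south-east run (percent of the substrate charged)

| time / h | target / % | substrate / % |
|---|---|---|
| 2.50 | 0 | 95.3 |
| 6.00 | 0.2 | 93.3 |
| 12.0 | 1.4 | 88.2 |
| 20.0 | 0.9 | 80.9 |
| 25.0 | 0.4 | 75.7 |
| 30.0 | 1.1 | 73.0 |
| 40.0 | 0.8 | 64.6 |

east run (percent of the substrate charged)

| time / d | target / % | substrate / % |
|---|---|---|
| 0.417 | 0 | 87.5 |
| 0.833 | 0 | 80.0 |
| 1.25 | 0 | 70.8 |
| 1.67 | 2.8 | 65.3 |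
| 2.00 | 4.0 | 60.0 |
| 2.50 | 2.2 | 52.3 |
| 3.00 | 4.3 | 45.8 |

north-west run (percent of the substrate charged)

| time / d | target / % | substrate / % |
|---|---|---|
| 0.250 | 0 | 94.0 |
| 0.333 | 0.4 | 92.3 |
| 0.500 | 0 | 86.6 |
| 0.833 | 0 | 80.5 |
| 1.25 | 3.5 | 67.6 |
| 2.08 | 9.6 | 57.8 |
| 3.00 | 18.5 | 47.2 |

(each reading ± 1 percentage point)

- the stated concentrations are those of everything mixed, before any reaction; amounts are the same in each set-up
- the earlier runs were read with a standard deviation of 1 percentage point
- the feed brings no volume worth counting
- the earlier runs were made in a closed, stirred flask

- the set-up with the highest amount of target at the outlet or at the end, in percent of the substrate put in ("none" if the first two lie within 2 percentage points) (winter / midnight / dawn / dusk / none)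
- amount of target at the outlet or at the end, in percent of the substrate put in, winter
- amount of target at the outlet or at the end, in percent of the substrate put in, midnight
- amount of target at the outlet or at the end, in percent of the substrate put in, dawn
- amount of target at the outlet or at the end, in percent of the substrate put in, dusk

In the north-west run, substrate fell from 94.0% to 47.2% between 0.250 d and 3.00 d. That gave a half-life T = 2.77 d, the time in which the substrate present is halved. The east run, with 15 mM of partner instead of 59 mM, stood at 45.8% at the same time, so I took T as free of partner.

I began with the substrate step alone. With n the number of half-lives counted and the loss taken as first-order, a closed flask keeps 0.5^n of its substrate, and a tank keeps 1/(1 + n ln(2)). Winter's charge enters on average at the middle of the feed, so I counted its time from there.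

> dawn: n = t/T = 1.08, left 47.2%
> winter: n = (t − feed time/2)/T = 0.651, left 63.7%
> midnight: n = 1.08, left 57.1%
> dusk: n = 5.42, left 21.0%

Then I added the partner step. Target stayed near zero up to 0.833 d in the north-west run, and at 3.00 d it stood at 18.5% there against 4.3% in the east run. Scaling the north-west target by the partner charge gave me about 9.22% target for dawn, where 52.8% of the substrate was gone by my count.

Last came partner's own use: at 0.948 equivalents it is the limiting reagent, and I expected its use to weigh on dusk, whose count is larger than dawn's. I expected dusk first and winter, whose count is smaller than dawn's, below dawn.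

The forecast gave winter 4.6%, midnight 11.2%, dawn 10% and dusk 42%, with the words “Dusk is clearly best, although it relies on extrapolation”.

The flask gave dusk as best, with winter 4.50%, midnight 13.7%, dawn 11.3% and dusk 35.1%, so dusk stood 6.9 percentage points below the forecast.

    intermediate A ⇌ intermediate B (K = 2.40, k = 0.0267 /h)
    partner + intermediate D → target (k = 2.11 /M/h)
    substrate ⇌ intermediate A (K = 2.09, k = 0.0121 /h)
    partner + intermediate B → intermediate D (k = 1.95 /M/h)
    intermediate B ⇌ intermediate C (K = 0.240, k = 0.0337 /h)

In winter at 3.00 d, the forward step of substrate into intermediate A, taken alone, had a half-life of 2.4 d, longer than the 1.1 d of the forward step of intermediate A into intermediate B. Winter then still held 63.5% substrate against 4.50% target. Winter read at 8.0 d counts 2.46 half-lives, which leaves 18.2%, and that flask held 21.7% substrate.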